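**Plan**
1. Retrosynthesis: the butenolide is taken back to a 3-furyl ring, and ring A is then opened at C1–C2. In ring A the C1 carbinol and the exocyclic C4=C18 methylene flank the two methylenes C2 and C3 (a bishomoallylic alcohol), which is the array left by a reductive aldehyde/1,3-diene coupling.
2. The ring-closure precursor is therefore a complete ring B with a formyl group on C10 and a 2-substituted butadiene, C4(=C18)–C3=C2, on C5.
3. Further cuts: diene to ethynyl (ethylene enyne metathesis), 7,8-diol to the C7=C8 alkene, C17/C6–O to an enone by 1,3-transposition, C9–C11 by aldol, C9–C20 by alkylation, ring B (C5–C6 and C9–C10) by a Diels–Alder reaction.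
4. Forward order: ring B first, then its substituents and oxygen pattern, ring A by a SmI2 ketyl/diene 6-endo cyclisation, the butenolide last.
5. Stereochemistry: C5 and C10 from the catalytic asymmetric Diels–Alder step (trans C4/C1 from the E-enal); C9 and C11 from an aldol anti to the C10 ester through a closed chair; C6, C7 and C8 by β-face hydride addition and β-face osmylation; C1 in the ring closure (equatorial O–Sm).

Key step: step 18

Remark: atoms carry clerodane numbers throughout (ring A C1–C5 and C10; ring B C5–C10; side chain C11–C16; C17 on C8, C18 on C4, C19 on C5, C20 on C9); α and β mean below and above ring B drawn as in the target (H-10 β); the target is read as (1R,5R,6R,7S,8R,9S,10S,11S).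
Remark: 2-(furan-3-yl)ethanol is taken as a catalogue compound, and the enantiomer of the diol catalyst in step 1 is the one that gives the configuration drawn.

Step 1
Reactants: 1 (E)-3-(tert-butyldimethylsilyloxy)-N,N-dimethylbuta-1,3-dien-1-amine; 2 ethyl (E)-3-methyl-4-oxobut-2-enoate
Product: 3 Diels–Alder adduct (ring B: ester α on C10; CH3 α and CHO β on C5; NMe2 β on C6; C7=C8 silyl enol ether)
Conditions: 2,2-dimethyl-α,α,α′,α′-tetra(1-naphthyl)-1,3-dioxolane-4,5-dimethanol (1-naphthyl-TADDOL, 20 mol %, enantiomer matched to the configuration drawn), toluene, –78 °C; crude adduct used directly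
Reagents that add atoms: none
Why: Hydrogen-bond-catalysed asymmetric Diels–Alder reaction of an aminosiloxydiene with an α-substituted enal: the nucleophilic CH2 terminus of 1 bonds to the β-carbon of the activated enal (C10) and the amino-bearing terminus to its α-carbon (the C5 quaternary centre), the E geometry of 2 places the formyl group (C4) and the ester (C1) trans, and the chiral diol, hydrogen-bonded to the formyl oxygen, blocks one face of the enal so that C5 and C10 are set absolutely (the C6 amino centre is lost in step 2).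

Step 2
Reactants: 3 Diels–Alder adduct
Product: 5 enone ethyl (1R,2R)-2-ethynyl-2-methyl-5-oxocyclohex-3-ene-1-carboxylate, via alkynyl silyl enol ether 4 (not isolated)
Conditions: dimethyl (1-diazo-2-oxopropyl)phosphonate, K2CO3, EtOH, 0 °C → rt; then 1 M HCl, THF, 0 °C
Reagents that add atoms: dimethyl (1-diazo-2-oxopropyl)phosphonate, COP(=O)(OC)C(=[N+]=[N-])C(C)=O
Why: Seyferth–Gilbert homologation with the Ohira–Bestmann reagent converts the non-enolisable neopentyl aldehyde into the ethynyl group (the masked diene) without touching C5 or C10, and the acid then hydrolyses the silyl enol ether and eliminates dimethylamine (β-elimination) to give the C8 ketone conjugated with C6=C7.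

Step 3
Reactants: 5 enone
Product: 6 methyl enone (C9 CH3 trans to the C10 ester)
Conditions: LiN(i-Pr)2 (1.05 equiv), THF, –78 °C; MeI, –78 → –30 °C
Reagents that add atoms: iodomethane, CI
Why: Kinetic α′-alkylation of an enone enolate: C9 is the only position that can be enolised (C5 is quaternary, and the ester α-proton and the alkyne proton are less acidic), and methyl iodide enters trans to the C10 ester, although the C9 configuration is of no consequence because C9 is enolised again in step 5.

Step 4
Reactants: 7 2-(furan-3-yl)ethanol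
Product: 8 2-(furan-3-yl)acetaldehyde
Conditions: Dess–Martin periodinane, pyridine, CH2Cl2, 0 °C → rt; used at once
Reagents that add atoms: none
Why: Dess–Martin oxidation of a primary alcohol under buffered conditions should give the enolisable arylacetaldehyde without over-oxidation or self-condensation; no stereocentre is formed.

Step 5
Reactants: 6 methyl enone; 8 2-(furan-3-yl)acetaldehyde
Product: 9 aldol (C9 quaternary: C20 α, C11 β; (11S)-hydroxyl; furan-3-ylmethyl on C11)
Conditions: LiN(i-Pr)2 (1.0 equiv), THF, –78 → –30 °C; CeCl3 (anhydrous), –78 °C; 8; AcOH, –78 °C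
Reagents that add atoms: none
Why: Directed aldol addition of the single possible, tetrasubstituted C8–C9 enolate (transmetalated to cerium to lower its basicity toward the enolisable aldehyde and to hold the aldolate against retro-aldol cleavage): the aldehyde adds to the β-face of C9, anti to the C10 ester, which sets the quaternary centre (C20 α, C11 β), and the closed Zimmerman–Traxler chair of this enolate (enolate oxygen cis to C20) with the aldehyde substituent equatorial places the new hydroxyl syn to C20, which corresponds to (11S).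

Step 6
Reactants: 9 aldol
Product: 10 silyl ether (11-O-SiMe2t-Bu)
Conditions: t-BuMe2SiOTf, 2,6-lutidine, CH2Cl2, –78 → 0 °C
Reagents that add atoms: tert-butyldimethylsilyl trifluoromethanesulfonate, CC(C)(C)[Si](C)(C)OS(=O)(=O)C(F)(F)F
Why: Silylation of the hindered secondary alcohol with a silyl triflate and a non-nucleophilic base masks the β-hydroxy ketone against retro-aldol cleavage in step 7 and against oxidation in step 8; no stereocentre is changed.

Step 7
Reactants: 10 silyl ether
Product: 11 tertiary allylic alcohol (C8 bearing C17 and OH, epimer mixture; C6=C7)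
Conditions: MeLi (3 equiv), CeCl3, THF, –78 °C; H2O
Reagents that add atoms: methyllithium, [Li]C
Why: 1,2-Addition of the weakly basic methylcerium reagent to the hindered enone carbonyl, which is faster than attack at the doubly neopentyl ester (one equivalent is consumed by the alkyne proton), installs C17; the configuration of the new C8 carbinol does not matter because C8 becomes sp2 in step 8.

Step 8
Reactants: 11 tertiary allylic alcohol
Product: 12 transposed enone (C6 ketone; C7=C8 bearing C17)
Conditions: pyridinium chlorochromate [C5H5NH][CrO3Cl], 4 Å molecular sieves, CH2Cl2, rt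
Reagents that add atoms: pyridinium chlorochromate, [O-][Cr](=O)(=O)Cl.c1cc[nH+]cc1
Why: Dauben–Babler oxidative 1,3-transposition: the tertiary allylic chromate ester undergoes a [3,3] shift to C6 and is oxidised there, which moves the oxygen function from C8 to C6 and gives the C6 ketone conjugated with the C7=C8 bond that now carries C17; no stereocentre is formed.

Step 9
Reactants: 12 transposed enone
Product: 13 diol (C10–CH2OH and 6α-OH; 11-O-silyl)
Conditions: LiAlH4, THF, –40 → 0 °C; aq potassium sodium tartrate
Reagents that add atoms: none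
Why: Hydride reduction with LiAlH4: the enone is reduced 1,2 from the β-face, which carries only the slim ethynyl group on C5 and H-10, while the α-face carries the C19 methyl and the C10 ester, so that the 6α-alcohol should result, and the C1 ester is reduced to the primary alcohol in the same operation.

Step 10
Reactants: 13 diol
Product: 14 triol (C10–CH2OH, 6α-OH, (11S)-OH)
Conditions: Bu4NF, THF, rt → 45 °C
Reagents that add atoms: none
Why: Fluoride-mediated desilylation frees the C11 hydroxyl now that no ketone remains for a retro-aldol reaction; no stereocentre is changed.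

Step 11
Reactants: 14 triol
Product: 15 primary silyl ether (C1–O–SiMe2t-Bu; 6α-OH and 11-OH free)
Conditions: t-BuMe2SiCl (1.1 equiv), imidazole, CH2Cl2, 0 °C
Reagents that add atoms: tert-butyldimethylsilyl chloride, CC(C)(C)[Si](C)(C)Cl
Why: Selective silylation of the only primary hydroxyl (on C1) with a bulky silyl chloride leaves the two hindered secondary hydroxyls on C6 and C11 free for the next step.

Step 12
Reactants: 15 primary silyl ether
Product: 16 diacetate (6α-OAc, 11-OAc)
Conditions: Ac2O, 4-(dimethylamino)pyridine (cat.), pyridine, rt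
Reagents that add atoms: acetic anhydride, CC(=O)OC(C)=O
Why: Acylation under 4-(dimethylamino)pyridine catalysis converts both secondary alcohols into the 6α- and 11-acetates of the target in one operation with retention at both centres.

Step 13
Reactants: 16 diacetate
Product: 17 diol (7β-OH, 8β-OH; C17 α)
Conditions: OsO4 (1.1 equiv), pyridine, THF, 0 °C; aq NaHSO3
Reagents that add atoms: osmium tetroxide, O=[Os](=O)(=O)=O
Why: Syn-dihydroxylation with OsO4 of the trisubstituted C7=C8 alkene from the β-face, anti to the allylic 6α-acetate and to the α-oriented C19 and C20 methyl groups (in the reactive half-chair the β-substituents on C5 and C9 are both equatorial), should set the 7β- and 8β-hydroxyls, and the stoichiometric reagent reacts much faster with this alkene than with the furan or the alkyne.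

Step 14
Reactants: 17 diol
Product: 18 isobutyrate (7β-O-isobutyryl; 8β-OH free)
Conditions: (i-PrCO)2O, Et3N, 4-(dimethylamino)pyridine (cat.), CH2Cl2, 0 °C → rt
Reagents that add atoms: isobutyric anhydride, CC(C)C(=O)OC(=O)C(C)C
Why: Acylation of the secondary 7β-hydroxyl with the anhydride under 4-(dimethylamino)pyridine catalysis; the tertiary 8β-hydroxyl is too hindered to react, so no protecting group is needed.

Step 15
Reactants: 18 isobutyrate
Product: 19 primary alcohol (C10–CH2OH)
Conditions: HF·pyridine, pyridine, THF, 0 °C → rt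
Reagents that add atoms: none
Why: Cleavage of the primary silyl ether with buffered HF·pyridine, conditions under which the three esters, the tertiary alcohol and the furan should persist; no stereocentre is changed.

Step 16
Reactants: 19 primary alcohol
Product: 20 dienyl alcohol (C5 bearing C4(=C18H2)–C3H=C2H2)
Conditions: ethylene (1 atm), second-generation Grubbs catalyst RuCl2(=CHPh)(H2IMes)(PCy3) (10 mol %), toluene, 80 °C
Reagents that add atoms: ethylene, C=C
Why: Ruthenium-carbene-catalysed cross enyne metathesis with ethylene converts the terminal alkyne into the 2-substituted 1,3-butadiene C4(=C18)–C3=C2, both ethylene carbons being incorporated; the free alcohol, the esters and the furan are tolerated and no stereocentre is formed.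

Step 17
Reactants: 20 dienyl alcohol
Product: 21 dienyl aldehyde (C10–CHO)
Conditions: Dess–Martin periodinane, pyridine, CH2Cl2, 0 °C → rt; used at once
Reagents that add atoms: none
Why: Dess–Martin oxidation of the neopentyl primary alcohol to the C1 aldehyde under buffered conditions, which leave the tertiary alcohol, the diene and the furan untouched and should not epimerise C10 (the formyl group is equatorial).

Step 18
Reactants: 21 dienyl aldehyde
Product: 24 ring-closed furan (1β-OH; C4=C18 exocyclic; trans-decalin), via samarium ketyl 22 (not isolated), via allylsamarium 23 (not isolated)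
Conditions: SmI2 (3 equiv), HMPA (12 equiv), t-BuOH (3 equiv), THF, –78 → –20 °C, slow addition of 21
Reagents that add atoms: none
Why: Proposed new method: single-electron reduction of the C1 aldehyde gives a samarium ketyl that adds 6-endo-trig to C2, the unsubstituted terminus of the s-trans 2-substituted butadiene, to give a delocalised C3–C4–C18 allyl radical; a second electron transfer gives an allylsamarium with the metal on the primary C18 terminus, which t-BuOH protonates at C3 (SE2′), leaving the exocyclic C4=C18 methylene. The closest known reactions are SmI2/HMPA ketyl–olefin cyclisations onto activated alkenes (styrenes, enoates) and the γ-protonation of allylsamarium species formed in SmI2 reductions of allylic esters. Ring A closes in the 6-endo mode because 5-exo attack at C3 would give an unstabilised primary radical and 5-endo attack at C18 is stereoelectronically disfavoured. C1 is set in a chair-like transition state built on the trans-diequatorial C5 and C10 substituents of ring B (hence the trans-decalin), with the bulky O–Sm group equatorial (β) to avoid a syn-pentane contact with the axial C20 methyl, which corresponds to (1R). The step needs reduction of the aldehyde alone in the presence of three esters, a furan and a tertiary alcohol, which is secured because none of these is reduced by SmI2/HMPA at low temperature and none sits β to the ketyl or to the allyl anion, and it needs protonation at C3 and not at C18, which is the kinetic site for a primary-bound allyl metal.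

Step 19
Reactants: 24 ring-closed furan
Product: 26 target CNP0254453.1, via hydroxybutenolide 25 (not isolated)
Conditions: O2, hν (visible), tetraphenylporphyrin (cat.), i-Pr2NEt, CH2Cl2, –78 °C → rt; then NaBH4, EtOH, 0 °C; 1 M HCl
Reagents that add atoms: oxygen, O=O
Why: Sensitised photo-oxygenation of the 3-substituted furan ([4+2] addition of singlet oxygen followed by amine-induced Kornblum–DeLaMare opening at the less hindered α-position) should give the 4-substituted 5-hydroxybutenolide, whose masked aldehyde is reduced by NaBH4 and relactonises on acidification to the 13-en-15,16-olide, while the hindered 1,1-disubstituted C4=C18 alkene reacts far more slowly with singlet oxygen and no stereocentre of the core is touched.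

**Compound list**
1 | (E)-3-(tert-butyldimethylsilyloxy)-N,N-dimethylbuta-1,3-dien-1-amine | CN(C)/C=C/C(=C)O[Si](C)(C)C(C)(C)C | starting material
2 | ethyl (E)-3-methyl-4-oxobut-2-enoate | CCOC(=O)/C=C(\C)C=O | starting material
3 | Diels–Alder adduct, ethyl 5-(tert-butyldimethylsilyloxy)-3-(dimethylamino)-2-formyl-2-methylcyclohex-4-ene-1-carboxylate (C10 ester α; C5 CH3 α, CHO β; C6 NMe2 β) | [C@H]1(C(=O)OCC)[C@](C)(C=O)[C@H](N(C)C)C=C(O[Si](C)(C)C(C)(C)C)C1 | intermediate
4 | alkynyl silyl enol ether, ethyl 5-(tert-butyldimethylsilyloxy)-3-(dimethylamino)-2-ethynyl-2-methylcyclohex-4-ene-1-carboxylate | [C@H]1(C(=O)OCC)[C@](C)(C#C)[C@H](N(C)C)C=C(O[Si](C)(C)C(C)(C)C)C1 | intermediate (not isolated)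
5 | enone, ethyl (1R,2R)-2-ethynyl-2-methyl-5-oxocyclohex-3-ene-1-carboxylate (C8 ketone, C6=C7, ethynyl β on C5) | [C@H]1(C(=O)OCC)[C@](C)(C#C)C=CC(=O)C1 | intermediate
6 | methyl enone, ethyl 2-ethynyl-2,6-dimethyl-5-oxocyclohex-3-ene-1-carboxylate (C9 CH3 trans to the ester) | [C@H]1(C(=O)OCC)[C@](C)(C#C)C=CC(=O)[C@@H]1C | intermediate
7 | 2-(furan-3-yl)ethanol | OCCc1ccoc1 | starting material
8 | 2-(furan-3-yl)acetaldehyde | O=CCc1ccoc1 | intermediate
9 | aldol, ethyl 2-ethynyl-6-[(1S)-2-(furan-3-yl)-1-hydroxyethyl]-2,6-dimethyl-5-oxocyclohex-3-ene-1-carboxylate (C20 α, C11 β) | [C@H]1(C(=O)OCC)[C@](C)(C#C)C=CC(=O)[C@]1(C)[C@H](Cc1ccoc1)O | intermediate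
10 | silyl ether of 9 (11-O-SiMe2t-Bu) | [C@H]1(C(=O)OCC)[C@](C)(C#C)C=CC(=O)[C@]1(C)[C@H](Cc1ccoc1)O[Si](C)(C)C(C)(C)C | intermediate
11 | tertiary allylic alcohol (C8 bearing C17 and OH, epimer mixture; C6=C7) | [C@H]1(C(=O)OCC)[C@](C)(C#C)C=CC(C)(O)[C@]1(C)[C@H](Cc1ccoc1)O[Si](C)(C)C(C)(C)C | intermediate
12 | transposed enone (C6 ketone, C7=C8 bearing C17; C10 ester; 11-O-silyl) | [C@H]1(C(=O)OCC)[C@](C)(C#C)C(=O)C=C(C)[C@]1(C)[C@H](Cc1ccoc1)O[Si](C)(C)C(C)(C)C | intermediate
13 | diol (C10–CH2OH, 6α-OH; 11-O-silyl) | [C@H]1(CO)[C@](C)(C#C)[C@@H](O)C=C(C)[C@]1(C)[C@H](Cc1ccoc1)O[Si](C)(C)C(C)(C)C | intermediate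
14 | triol (C10–CH2OH, 6α-OH, (11S)-OH) | [C@H]1(CO)[C@](C)(C#C)[C@@H](O)C=C(C)[C@]1(C)[C@H](Cc1ccoc1)O | intermediate
15 | primary silyl ether (C1–O–SiMe2t-Bu; 6α-OH, 11-OH) | [C@H]1(CO[Si](C)(C)C(C)(C)C)[C@](C)(C#C)[C@@H](O)C=C(C)[C@]1(C)[C@H](Cc1ccoc1)O | intermediate
16 | diacetate (6α-OAc, 11-OAc; C7=C8) | [C@H]1(CO[Si](C)(C)C(C)(C)C)[C@](C)(C#C)[C@@H](OC(C)=O)C=C(C)[C@]1(C)[C@H](Cc1ccoc1)OC(C)=O | intermediate
17 | diol (7β-OH, 8β-OH) | [C@H]1(CO[Si](C)(C)C(C)(C)C)[C@](C)(C#C)[C@@H](OC(C)=O)[C@H](O)[C@](C)(O)[C@]1(C)[C@H](Cc1ccoc1)OC(C)=O | intermediate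
18 | isobutyrate (7β-O-isobutyryl, 8β-OH) | [C@H]1(CO[Si](C)(C)C(C)(C)C)[C@](C)(C#C)[C@@H](OC(C)=O)[C@H](OC(=O)C(C)C)[C@](C)(O)[C@]1(C)[C@H](Cc1ccoc1)OC(C)=O | intermediate
19 | primary alcohol (C10–CH2OH; C5 ethynyl) | [C@H]1(CO)[C@](C)(C#C)[C@@H](OC(C)=O)[C@H](OC(=O)C(C)C)[C@](C)(O)[C@]1(C)[C@H](Cc1ccoc1)OC(C)=O | intermediate
20 | dienyl alcohol (C5 buta-1,3-dien-2-yl; C10–CH2OH) | [C@H]1(CO)[C@](C)(C(=C)C=C)[C@@H](OC(C)=O)[C@H](OC(=O)C(C)C)[C@](C)(O)[C@]1(C)[C@H](Cc1ccoc1)OC(C)=O | intermediate
21 | dienyl aldehyde (C10–CHO) | [C@H]1(C=O)[C@](C)(C(=C)C=C)[C@@H](OC(C)=O)[C@H](OC(=O)C(C)C)[C@](C)(O)[C@]1(C)[C@H](Cc1ccoc1)OC(C)=O | intermediate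
22 | samarium ketyl (C1 radical, O–SmI2) | [C@H]1([CH]O[Sm](I)I)[C@](C)(C(=C)C=C)[C@@H](OC(C)=O)[C@H](OC(=O)C(C)C)[C@](C)(O)[C@]1(C)[C@H](Cc1ccoc1)OC(C)=O | intermediate (not isolated)
23 | allylsamarium (ring A closed; C3=C4; C18–SmI2; C1–O–SmI2) | I[Sm](I)CC1=CC[C@@H](O[Sm](I)I)[C@H]2[C@@]1(C)[C@@H](OC(C)=O)[C@H](OC(=O)C(C)C)[C@](C)(O)[C@]2(C)[C@H](Cc1ccoc1)OC(C)=O | intermediate (not isolated)
24 | ring-closed furan, (11S)-6α,11-diacetoxy-15,16-epoxy-1β,8β-dihydroxy-7β-isobutyryloxycleroda-4(18),13(16),14-triene | C=C1CC[C@@H](O)[C@H]2[C@@]1(C)[C@@H](OC(C)=O)[C@H](OC(=O)C(C)C)[C@](C)(O)[C@]2(C)[C@H](Cc1ccoc1)OC(C)=O | intermediate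
25 | hydroxybutenolide (16-hydroxy-13-en-15,16-olide, C16 epimers) | C=C1CC[C@@H](O)[C@H]2[C@@]1(C)[C@@H](OC(C)=O)[C@H](OC(=O)C(C)C)[C@](C)(O)[C@]2(C)[C@H](CC1=CC(=O)OC1O)OC(C)=O | intermediate (not isolated)
26 | CNP0254453.1, (1R,5R,6R,7S,8R,9S,10S,11S)-6,11-diacetoxy-1,8-dihydroxy-7-isobutyryloxycleroda-4(18),13-dien-15,16-olide | C=C1CC[C@@H](O)[C@H]2[C@@]1(C)[C@@H](OC(C)=O)[C@H](OC(=O)C(C)C)[C@](C)(O)[C@]2(C)[C@H](CC1=CC(=O)OC1)OC(C)=O | target

Total step count: 19. Longest linear sequence: 18 steps (steps 1–3 and 5–19).

**Steps most likely to fail**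

First, step 18. The ketyl may be reduced further before it cyclises (simple reduction to the primary alcohol, or pinacol coupling), and the allylsamarium may be protonated at C18, which would move the double bond into ring A. The fallback uses known chemistry and sets out from compound 18. Cross enyne metathesis with ethylene (as in step 16) should give the silyl ether diene F1. Hydroboration of its monosubstituted C2=C3 vinyl group with 9-borabicyclo[3.3.1]nonane and oxidation with NaBO3·4H2O should give the homoallylic primary alcohol F2. I2, PPh3 and imidazole should convert it into the primary iodide F3. HF·pyridine then frees the C1 alcohol F4, and Dess–Martin oxidation gives the iodo aldehyde F5. An intramolecular samarium Barbier reaction (SmI2, HMPA, THF, –78 °C) closes the C1–C2 bond through a chair with the alkoxide equatorial, and the route is rejoined at compound 24.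

Second, step 5. Proton transfer from the enolisable aldehyde to the hindered enolate, retro-aldol cleavage and loss of face control are the likely failure processes. The fallback sets out from compound 6. Bromination of its lithium enolate with N-bromosuccinimide should give the α-bromo ketone F6. SmI2 (THF, –78 °C) in the presence of aldehyde 8 then generates a non-basic trivalent samarium enolate regiospecifically, which should add through the same chelated chair (samarium Reformatsky-type aldol). The route is rejoined at compound 9.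

Third, step 1. An uncatalysed background cycloaddition of the very reactive diene, and hydrogen bonding of the catalyst to the ester instead of the formyl group, may erode the enantioselectivity. The fallback replaces catalyst control by auxiliary control and sets out from compound 2. Condensation of 4-methoxybut-3-en-2-one with (2R,5R)-2,5-diphenylpyrrolidine (or its antipode, whichever matches the configuration drawn) gives the vinylogous amide F7. Silylation (KN(SiMe3)2, t-BuMe2SiCl) gives the C2-symmetric aminosiloxydiene F8. Thermal Diels–Alder reaction with 2 should give adduct F9 under control of the auxiliary. The conditions of step 2 then give alkyne F10 and, on acid treatment, release the auxiliary and rejoin the route at compound 5.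

**Further compounds**
F1 | step 18 | silyl ether diene (C1–O–SiMe2t-Bu; C5 buta-1,3-dien-2-yl) | [C@H]1(CO[Si](C)(C)C(C)(C)C)[C@](C)(C(=C)C=C)[C@@H](OC(C)=O)[C@H](OC(=O)C(C)C)[C@](C)(O)[C@]1(C)[C@H](Cc1ccoc1)OC(C)=O
F2 | step 18 | homoallylic primary alcohol (C2–OH) | [C@H]1(CO[Si](C)(C)C(C)(C)C)[C@](C)(C(=C)CCO)[C@@H](OC(C)=O)[C@H](OC(=O)C(C)C)[C@](C)(O)[C@]1(C)[C@H](Cc1ccoc1)OC(C)=O
F3 | step 18 | primary iodide (C2–I) | [C@H]1(CO[Si](C)(C)C(C)(C)C)[C@](C)(C(=C)CCI)[C@@H](OC(C)=O)[C@H](OC(=O)C(C)C)[C@](C)(O)[C@]1(C)[C@H](Cc1ccoc1)OC(C)=O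
F4 | step 18 | iodo alcohol (C10–CH2OH; C2–I) | [C@H]1(CO)[C@](C)(C(=C)CCI)[C@@H](OC(C)=O)[C@H](OC(=O)C(C)C)[C@](C)(O)[C@]1(C)[C@H](Cc1ccoc1)OC(C)=O
F5 | step 18 | iodo aldehyde (C10–CHO; C2–I) | [C@H]1(C=O)[C@](C)(C(=C)CCI)[C@@H](OC(C)=O)[C@H](OC(=O)C(C)C)[C@](C)(O)[C@]1(C)[C@H](Cc1ccoc1)OC(C)=O
F6 | step 5 | α-bromo ketone (C9 bearing Br and CH3, epimer mixture) | [C@H]1(C(=O)OCC)[C@](C)(C#C)C=CC(=O)C1(C)Br
F7 | step 1 | vinylogous amide, (E)-4-[(2R,5R)-2,5-diphenylpyrrolidin-1-yl]but-3-en-2-one | CC(=O)/C=C/N1[C@@H](c2ccccc2)CC[C@@H]1c1ccccc1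
F8 | step 1 | auxiliary diene, (E)-3-(tert-butyldimethylsilyloxy)-1-[(2R,5R)-2,5-diphenylpyrrolidin-1-yl]buta-1,3-diene | C=C(O[Si](C)(C)C(C)(C)C)/C=C/N1[C@@H](c2ccccc2)CC[C@@H]1c1ccccc1
F9 | step 1 | auxiliary-bearing Diels–Alder adduct (as 3, with the pyrrolidine on C6) | [C@H]1(C(=O)OCC)[C@](C)(C=O)[C@H](N2[C@@H](c3ccccc3)CC[C@@H]2c2ccccc2)C=C(O[Si](C)(C)C(C)(C)C)C1
F10 | step 1 | auxiliary-bearing alkyne (as 4, with the pyrrolidine on C6) | [C@H]1(C(=O)OCC)[C@](C)(C#C)[C@H](N2[C@@H](c3ccccc3)CC[C@@H]2c2ccccc2)C=C(O[Si](C)(C)C(C)(C)C)C1
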